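After 20.0 h the south-west run has 57.6 % of its substrate not yet turned into product. The flask has the same substrate and reagent charges but less free catalyst, so we expect it to reach that leftover later.

| flask | substrate | reagent | free catalyst | remark |
|---|---|---|---|---|
| east | 1.5 M | 1.32 M | 28 mM | run made earlier |
| north-east | 2.4 M | 1.32 M | 28 mM | run made earlier |
| south-west | 1.1 M | 1.32 M | 42 mM | run made earlier |
| flask | 1.1 M | 1.32 M | 28 mM |  |

| run | time / h | product / % |
|---|---|---|
| east | 3.00 | 3.6 |
| east | 6.00 | 7.3 |
| east | 10.0 | 10.9 |
| east | 12.0 | 16.0 |
| east | 15.0 | 19.3 |
| east | 20.0 | 24.6 |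
| north-east | 1.33 | 1.7 |
| north-east | 4.00 | 3.2 |
| north-east | 6.00 | 5.6 |
| north-east | 10.0 | 7.9 |
| north-east | 15.0 | 11.9 |
| north-east | 20.0 | 14.6 |
| south-west | 4.00 | 8.7 |
| south-west | 8.00 | 17.6 |
| south-west | 10.0 | 23.3 |
| south-west | 15.0 | 34.0 |
| south-west | 20.0 | 42.4 |

(standard deviation of a reading: 1 percentage point)

- factor on the rate of making product when 50 % of the substrate are converted if reagent is charged twice over
- factor on the rate when 50 % of the substrate are converted if free catalyst is charged at 150 mM instead

The south-west catalyst charge over the flask's is 1.50. We assume the rate is proportional to the catalyst charge, though no earlier run changes catalyst by itself. With substrate and reagent charges fixed, this clock factor then stretches each south-west hour onto a time–conversion master curve.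

South-west starts at 0.0217 h⁻¹ of the charge, so the flask should start at 0.0145 h⁻¹. Over its last stretch south-west makes 0.0168 h⁻¹, a reading of 0.772 of its start, with leftover factors of 0.618 for substrate and 0.682 for reagent. If both share one order, that order is 0.299.

At 50 % conversion, doubling the reagent raises the reagent present by a factor of 2.71, so we reckon a factor of 1.35 on the rate, which is a guess. At equal leftover the slowing cancels on the clock, so for 150 mM of catalyst we reckon a factor of 5.36.

The forecast gives 2.1 for reagent, higher than ours, and 2.5 for catalyst, lower than ours, with the catalyst figure resting on “a dimer resting state or saturation”.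

The flask gives 1.36 for reagent and 5.26 for catalyst.

    substrate + free catalyst → catalyst intermediate A (k = 2.40 L mol⁻¹ h⁻¹)
    reagent + catalyst intermediate A → catalyst intermediate B (k = 2.40 L mol⁻¹ h⁻¹)
    catalyst intermediate B ⇌ catalyst intermediate C (K = 2.10, k = 2.70 h⁻¹)
    catalyst intermediate C ⇌ by-product + catalyst intermediate D (K = 44.0 M, k = 4.90 h⁻¹)
    catalyst intermediate D → free catalyst + product (k = 34.0 h⁻¹)
    2 catalyst intermediate A ⇌ resting dimer (K = 78.0 L mol⁻¹, k = 2.60 L mol⁻¹ h⁻¹)

By the clock, the south-west reading of 42.4 % belongs at 30.0 h in the flask, which then holds 43.0 % product, and the flask with 150 mM of catalyst gives 5.26 against the clock's 5.36. The resting dimer, a form outside the working round that counts as two, holds 14.0 % of the catalyst charged in the flask at 30.0 h. Its formation and undoing are the largest single effect on the flask's apparent order in reagent at 50 % conversion, which is 0.79 with the dimer and 0.46 without it.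

The data were computed with constants of no real substance, noise included.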